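**Plan**

- Rings: A = benzo ring of the benzofuran, B = the aryl ring on C2, C = the dihydrofuran ring, D = the resorcinol ring. The retrosynthesis first cuts the aryl–vinyl bond C5–CH= (ring A C5–H plus a ring D styrene, joined by a tether-directed oxidative Heck reaction), then removes the tether and acyl groups, then opens ring C at C2–C3 (rhodium carbenoid C–H insertion), and last cuts the aryl–CH2CO2Me and ArO–CH2Ar bonds.
- Enabling feature: C3, next to C3a, carries the CH2OH arm trans to ring B. A 2-cyanobenzoate on that oxygen can reach only the positions meta to C3a. Of these, C7 is blocked by OMe, so only C5–H remains, and C5 is also para to the ring oxygen O1. Simple electrophilic substitution would not distinguish ring A from the equally electron-rich ring B.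
- Forward order: Mitsunobu ether, Reformatsky/Negishi arylacetate, diazo ester, ring C closed by 1,5 C–H insertion, epimerisation, reduction, benzyl-to-acetate exchange, tether, C5–H olefination, one-pot methanolysis of tether and acetates.
- Stereochemistry: C2 (R) comes from the chiral catalyst Rh2(S-PTTL)4 in the C–H insertion; C3 is set by thermodynamic epimerisation of the cis ester to trans; the E alkene comes from syn insertion and syn β-hydride elimination.
- The tether is a bond that the target does not contain; it leaves in the last step as methyl 2-cyanobenzoate.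

Key step: step 11

Assumption: Rh2(S-PTTL)4 is taken to give the (2R,3S)-cis ester; should the facial sense be the opposite, the mirror-image catalyst Rh2(R-PTTL)4 is used in step 4 with nothing else changed.

**Route**

Step 1
Reactants: 1 2-bromo-6-methoxyphenol; 2 [4-(benzyloxy)-3-methoxyphenyl]methanol
Product: 3 1-(benzyloxy)-4-[(2-bromo-6-methoxyphenoxy)methyl]-2-methoxybenzene
Conditions: PPh3, DIAD, THF, 0 °C to rt
Reagents that add atoms: none
Why: Mitsunobu etherification, in which the acidic ortho-bromophenol displaces the oxyphosphonium-activated primary benzylic alcohol under neutral conditions, so that no benzylic halide has to be made; no stereocentre is involved.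

Step 2
Reactants: 3 1-(benzyloxy)-4-[(2-bromo-6-methoxyphenoxy)methyl]-2-methoxybenzene
Product: 4 methyl 2-[2-{[4-(benzyloxy)-3-methoxyphenyl]methoxy}-3-methoxyphenyl]acetate
Conditions: BrZnCH2CO2Me (from methyl bromoacetate, Zn dust, cat. TMSCl, THF), Pd2(dba)3 (2 mol%), XPhos (8 mol%), THF, 65 °C
Reagents that add atoms: methyl bromoacetate, COC(=O)CBr, used as its zinc reagent bromo(2-methoxy-2-oxoethyl)zinc, COC(=O)C[Zn]Br
Why: Negishi-type arylation of a Reformatsky zinc enolate (oxidative addition of zerovalent palladium into the ortho-alkoxy aryl bromide, transmetalation, reductive elimination) should give the arylacetate without the strong base that would invite diarylation or Claisen condensation.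

Step 3
Reactants: 4 methyl 2-[2-{[4-(benzyloxy)-3-methoxyphenyl]methoxy}-3-methoxyphenyl]acetate
Product: 5 methyl 2-[2-{[4-(benzyloxy)-3-methoxyphenyl]methoxy}-3-methoxyphenyl]-2-diazoacetate
Conditions: p-ABSA, DBU, MeCN, 0 °C to rt
Reagents that add atoms: 4-acetamidobenzenesulfonyl azide (p-ABSA), CC(=O)Nc1ccc(cc1)S(=O)(=O)N=[N+]=[N-]
Why: Regitz diazo transfer, in which the DBU-generated arylacetate enolate attacks the terminal nitrogen of the sulfonyl azide and expels the sulfonamide, is the standard entry to aryl diazoacetates.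

Step 4
Reactants: 5 methyl 2-[2-{[4-(benzyloxy)-3-methoxyphenyl]methoxy}-3-methoxyphenyl]-2-diazoacetate
Product: 6 methyl (2R,3S)-2-[4-(benzyloxy)-3-methoxyphenyl]-7-methoxy-2,3-dihydro-1-benzofuran-3-carboxylate (cis)
Conditions: Rh2(S-PTTL)4, dirhodium tetrakis[N-phthaloyl-(S)-tert-leucinate] (2 mol%), toluene, −60 °C
Reagents that add atoms: none
Why: Intramolecular 1,5 C–H insertion of the donor/acceptor rhodium carbenoid into the electron-rich benzylic O–CH2 bond closes ring C by forming C2–C3; the concerted transition state should give the cis ester kinetically, and the chiral carboxylate ligands select one enantiotopic benzylic hydrogen, which sets C2 as R.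

Step 5
Reactants: 6 methyl (2R,3S)-2-[4-(benzyloxy)-3-methoxyphenyl]-7-methoxy-2,3-dihydro-1-benzofuran-3-carboxylate
Product: 7 methyl (2R,3R)-2-[4-(benzyloxy)-3-methoxyphenyl]-7-methoxy-2,3-dihydro-1-benzofuran-3-carboxylate (trans)
Conditions: NaOMe, MeOH/THF, rt
Reagents that add atoms: none
Why: Base-mediated epimerisation through the ester enolate at C3 relieves the cis aryl/ester eclipsing and should give the thermodynamically favoured trans ester, while C2 has no acidic hydrogen and keeps its configuration.

Step 6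
Reactants: 7 methyl (2R,3R)-2-[4-(benzyloxy)-3-methoxyphenyl]-7-methoxy-2,3-dihydro-1-benzofuran-3-carboxylate
Product: 8 [(2R,3S)-2-[4-(benzyloxy)-3-methoxyphenyl]-7-methoxy-2,3-dihydro-1-benzofuran-3-yl]methanol
Conditions: LiAlH4, THF, 0 °C
Reagents that add atoms: none
Why: Hydride reduction of the methyl ester to the primary alcohol leaves both stereocentres untouched (the C3 descriptor changes from R to S only because the substituent priorities change), and the ethers are inert.

Step 7
Reactants: 8 [(2R,3S)-2-[4-(benzyloxy)-3-methoxyphenyl]-7-methoxy-2,3-dihydro-1-benzofuran-3-yl]methanol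
Product: 9 4-[(2R,3S)-3-(hydroxymethyl)-7-methoxy-2,3-dihydro-1-benzofuran-2-yl]-2-methoxyphenol
Conditions: H2 (1 atm), 10% Pd/C, EtOAc, rt
Reagents that add atoms: none
Why: Hydrogenolysis of the aryl benzyl ether over palladium on carbon is much faster than cleavage of the cyclic benzylic C2–O1 bond and is done here, before any alkene is in the molecule.

Step 8
Reactants: 9 4-[(2R,3S)-3-(hydroxymethyl)-7-methoxy-2,3-dihydro-1-benzofuran-2-yl]-2-methoxyphenol
Product: 10 4-[(2R,3S)-3-(hydroxymethyl)-7-methoxy-2,3-dihydro-1-benzofuran-2-yl]-2-methoxyphenyl acetate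
Conditions: Ac2O (1.1 equiv), 1 M NaOH aq, THF, 0 °C
Reagents that add atoms: acetic anhydride, CC(=O)OC(C)=O
Why: Under Schotten–Baumann conditions only the phenoxide is acetylated and the non-ionised primary alcohol stays free; the acetate later lowers the electron density of ring B.

Step 9
Reactants: 10 4-[(2R,3S)-3-(hydroxymethyl)-7-methoxy-2,3-dihydro-1-benzofuran-2-yl]-2-methoxyphenyl acetate
Product: 11 [(2R,3S)-2-[4-(acetyloxy)-3-methoxyphenyl]-7-methoxy-2,3-dihydro-1-benzofuran-3-yl]methyl 2-cyanobenzoate
Conditions: 2-cyanobenzoyl chloride, pyridine, CH2Cl2, 0 °C to rt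
Reagents that add atoms: 2-cyanobenzoyl chloride, N#Cc1ccccc1C(Cl)=O
Why: Acylation of the primary alcohol with the acid chloride and pyridine installs the nitrile tether on the C3 arm, trans to ring B so that it can fold over ring A; DMAP is left out to avoid acetyl transfer from the aryl acetate.

Step 10
Reactants: 12 3,5-dihydroxybenzaldehyde
Product: 14 5-ethenylbenzene-1,3-diyl diacetate (3,5-diacetoxystyrene), via 3,5-dihydroxystyrene 13 (not isolated)
Conditions: Ph3PCH3Br (1.5 equiv), KOtBu (3.5 equiv), THF, 0 °C to rt; then Ac2O (3 equiv), 0 °C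
Reagents that add atoms: methyltriphenylphosphonium bromide, C[P+](c1ccccc1)(c1ccccc1)c1ccccc1.[Br-]; acetic anhydride, CC(=O)OC(C)=O
Why: Wittig methylenation of the aldehyde as its bis-phenoxide, followed by acetylation of the potassium phenoxides in the same flask, avoids isolating the polymerisation-prone dihydroxystyrene.

Step 11
Reactants: 11 [(2R,3S)-2-[4-(acetyloxy)-3-methoxyphenyl]-7-methoxy-2,3-dihydro-1-benzofuran-3-yl]methyl 2-cyanobenzoate; 14 5-ethenylbenzene-1,3-diyl diacetate (2 equiv)
Product: 15 [(2R,3S)-2-[4-(acetyloxy)-3-methoxyphenyl]-5-[(E)-2-[3,5-bis(acetyloxy)phenyl]ethenyl]-7-methoxy-2,3-dihydro-1-benzofuran-3-yl]methyl 2-cyanobenzoate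
Conditions: Pd(OAc)2 (10 mol%), N-acetylglycine (20 mol%), AgOAc (3 equiv), HFIP, 80 °C
Reagents that add atoms: none
Why: Proposed new method: the nitrile nitrogen of the 2-cyanobenzoate tether binds divalent palladium end-on and, through a twelve-membered cyclophane-like transition state (C5, C4, C3a, C3, CH2, O, C=O, two benzoate carbons, the nitrile C and N, Pd), holds it over C5–H, which is cleaved by concerted metalation–deprotonation with the N-acetylglycinate ligand as internal base; the aryl–palladium species then inserts styrene 14 at its terminal carbon, syn β-hydride elimination releases the stilbene, and AgOAc returns zerovalent palladium to the divalent state. The closest known reaction type is the nitrile-template-directed meta-C–H olefination (a directed Fujiwara–Moritani reaction) of arylacetic acid, hydrocinnamic acid, benzyl alcohol and 2-arylethanol derivatives with acrylates, which runs through macrocyclic transition states of the same size; what is new is the benzoate-linked tether on a fused dihydrobenzofuran and a styrene as the olefin. No ring of the target is closed, the palladacycle being only transient. No stereocentre is formed: C2 and C3 are untouched because C3 has no acidic hydrogen next to a carbonyl and the ring B acetate holds back ionisation of the C2–O1 bond in HFIP, and the E geometry follows from syn insertion and syn elimination. The step needs C5 selectivity over C4, C6 and ring B, and this is secured because the tether spans only to the positions meta to C3a, of which C7 is blocked by OMe, because C5 is also the electronically favoured site para to O1, because C4 is too close and hindered, and because ring B is deactivated by its acetate and carries no tether.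

Step 12
Reactants: 15 [(2R,3S)-2-[4-(acetyloxy)-3-methoxyphenyl]-5-[(E)-2-[3,5-bis(acetyloxy)phenyl]ethenyl]-7-methoxy-2,3-dihydro-1-benzofuran-3-yl]methyl 2-cyanobenzoate
Product: 16 gnetofuran A, 5-[(E)-2-[(2R,3S)-2-(4-hydroxy-3-methoxyphenyl)-3-(hydroxymethyl)-7-methoxy-2,3-dihydro-1-benzofuran-5-yl]ethenyl]benzene-1,3-diol
Conditions: K2CO3, MeOH (degassed), 0 °C to rt; then aq NH4Cl
Reagents that add atoms: none
Why: Zemplén-type transesterification should cleave the three aryl acetates and the activated 2-cyanobenzoate tether in one operation at or below room temperature, mild enough for the trans-dihydrobenzofuran and the E-stilbene to survive when oxygen is excluded.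

**Compound list**

1 | 2-bromo-6-methoxyphenol | COc1cccc(Br)c1O | starting material
2 | [4-(benzyloxy)-3-methoxyphenyl]methanol | COc1cc(CO)ccc1OCc1ccccc1 | starting material
3 | 1-(benzyloxy)-4-[(2-bromo-6-methoxyphenoxy)methyl]-2-methoxybenzene | COc1cccc(Br)c1OCc1ccc(OCc2ccccc2)c(OC)c1 | intermediate
4 | methyl 2-[2-{[4-(benzyloxy)-3-methoxyphenyl]methoxy}-3-methoxyphenyl]acetate | COC(=O)Cc1cccc(OC)c1OCc1ccc(OCc2ccccc2)c(OC)c1 | intermediate
5 | methyl 2-[2-{[4-(benzyloxy)-3-methoxyphenyl]methoxy}-3-methoxyphenyl]-2-diazoacetate | COC(=O)C(=[N+]=[N-])c1cccc(OC)c1OCc1ccc(OCc2ccccc2)c(OC)c1 | intermediate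
6 | methyl (2R,3S)-2-[4-(benzyloxy)-3-methoxyphenyl]-7-methoxy-2,3-dihydro-1-benzofuran-3-carboxylate (cis) | COc1cc([C@@H]2Oc3c(OC)cccc3[C@@H]2C(=O)OC)ccc1OCc1ccccc1 | intermediate
7 | methyl (2R,3R)-2-[4-(benzyloxy)-3-methoxyphenyl]-7-methoxy-2,3-dihydro-1-benzofuran-3-carboxylate (trans) | COc1cc([C@@H]2Oc3c(OC)cccc3[C@H]2C(=O)OC)ccc1OCc1ccccc1 | intermediate
8 | [(2R,3S)-2-[4-(benzyloxy)-3-methoxyphenyl]-7-methoxy-2,3-dihydro-1-benzofuran-3-yl]methanol | COc1cc([C@@H]2Oc3c(OC)cccc3[C@H]2CO)ccc1OCc1ccccc1 | intermediate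
9 | 4-[(2R,3S)-3-(hydroxymethyl)-7-methoxy-2,3-dihydro-1-benzofuran-2-yl]-2-methoxyphenol | COc1cc([C@@H]2Oc3c(OC)cccc3[C@H]2CO)ccc1O | intermediate
10 | 4-[(2R,3S)-3-(hydroxymethyl)-7-methoxy-2,3-dihydro-1-benzofuran-2-yl]-2-methoxyphenyl acetate | COc1cc([C@@H]2Oc3c(OC)cccc3[C@H]2CO)ccc1OC(C)=O | intermediate
11 | [(2R,3S)-2-[4-(acetyloxy)-3-methoxyphenyl]-7-methoxy-2,3-dihydro-1-benzofuran-3-yl]methyl 2-cyanobenzoate | COc1cc([C@@H]2Oc3c(OC)cccc3[C@H]2COC(=O)c2ccccc2C#N)ccc1OC(C)=O | intermediate
12 | 3,5-dihydroxybenzaldehyde | O=Cc1cc(O)cc(O)c1 | starting material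
13 | 3,5-dihydroxystyrene (5-ethenylbenzene-1,3-diol) | C=Cc1cc(O)cc(O)c1 | intermediate
14 | 5-ethenylbenzene-1,3-diyl diacetate (3,5-diacetoxystyrene) | C=Cc1cc(OC(C)=O)cc(OC(C)=O)c1 | intermediate
15 | [(2R,3S)-2-[4-(acetyloxy)-3-methoxyphenyl]-5-[(E)-2-[3,5-bis(acetyloxy)phenyl]ethenyl]-7-methoxy-2,3-dihydro-1-benzofuran-3-yl]methyl 2-cyanobenzoate | COc1cc([C@@H]2Oc3c(OC)cc(/C=C/c4cc(OC(C)=O)cc(OC(C)=O)c4)cc3[C@H]2COC(=O)c2ccccc2C#N)ccc1OC(C)=O | intermediate
16 | gnetofuran A | COc1cc([C@@H]2Oc3c(OC)cc(/C=C/c4cc(O)cc(O)c4)cc3[C@H]2CO)ccc1O | target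

**Step count and risks**

Total steps: 12. Longest linear sequence: 11 steps (steps 1 to 9, 11 and 12); step 10 is a one-step side branch.

Steps most likely to fail:

1. Step 11 (proposed new method). The tether may not deliver palladium to C5–H fast enough, so that untethered palladation of ring B or ring D, oligomerisation of the styrene or solvolytic loss of the tether take over. The fallback uses known chemistry and sets out from 10. Acetylation of the primary alcohol (Ac2O, pyridine) should give [(2R,3S)-2-[4-(acetyloxy)-3-methoxyphenyl]-7-methoxy-2,3-dihydro-1-benzofuran-3-yl]methyl acetate F1. Sterically governed iridium-catalysed C–H borylation ([Ir(OMe)(cod)]2, 4,4'-di-tert-butyl-2,2'-bipyridine, B2pin2, THF, 80 °C) should then attack C5–H, the only aromatic C–H of F1 without an ortho substituent, and give the C5 pinacol boronate F2. Oxidative Heck coupling of F2 with styrene 14 (Pd(OAc)2, 2,9-dimethyl-1,10-phenanthroline, O2, DMF, 50 °C) should give gnetofuran A tetraacetate F3, and methanolysis as in step 12 (K2CO3, MeOH) brings the route back at 16.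

2. Step 4. Facial selectivity of the carbenoid insertion may be incomplete, because the O–CH2 group is flanked by the methoxy group and may not sit well in the chiral pocket. The fallback replaces asymmetric catalysis by resolution and sets out from 5. Rh2(OAc)4 in CH2Cl2 should give the racemic cis ester F4, NaOMe in MeOH the racemic trans ester F5, and LiAlH4 the racemic trans alcohol F6. Preparative chromatography on a chiral stationary phase then separates 8 from its (2S,3R) enantiomer F7, and the route is rejoined at 8.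

3. Step 2. Oxidative addition and transmetalation at the hindered ortho-alkoxy bromide may be slow, so that protodebromination and protonation of the zinc enolate compete. The fallback builds the diazo ester without an arylacetate and sets out from 3. Bromine–lithium exchange (n-BuLi, THF, −78 °C) and acylation with dimethyl oxalate should give the α-keto ester methyl 2-[2-{[4-(benzyloxy)-3-methoxyphenyl]methoxy}-3-methoxyphenyl]-2-oxoacetate F8. Condensation with tosylhydrazide (MeOH, 60 °C) should give the tosylhydrazone F9, and Bamford–Stevens elimination (DBU, CH2Cl2, rt) brings the route back at 5, bypassing 4.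

Further compounds
F1 | step 11 | [(2R,3S)-2-[4-(acetyloxy)-3-methoxyphenyl]-7-methoxy-2,3-dihydro-1-benzofuran-3-yl]methyl acetate | COc1cc([C@@H]2Oc3c(OC)cccc3[C@H]2COC(C)=O)ccc1OC(C)=O
F2 | step 11 | [(2R,3S)-2-[4-(acetyloxy)-3-methoxyphenyl]-7-methoxy-5-(4,4,5,5-tetramethyl-1,3,2-dioxaborolan-2-yl)-2,3-dihydro-1-benzofuran-3-yl]methyl acetate | COc1cc([C@@H]2Oc3c(OC)cc(B4OC(C)(C)C(C)(C)O4)cc3[C@H]2COC(C)=O)ccc1OC(C)=O
F3 | step 11 | gnetofuran A tetraacetate | COc1cc([C@@H]2Oc3c(OC)cc(/C=C/c4cc(OC(C)=O)cc(OC(C)=O)c4)cc3[C@H]2COC(C)=O)ccc1OC(C)=O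
F4 | step 4 | racemic cis ester, methyl (2R,3S)- and (2S,3R)-2-[4-(benzyloxy)-3-methoxyphenyl]-7-methoxy-2,3-dihydro-1-benzofuran-3-carboxylate (1:1) | COc1cc([C@@H]2Oc3c(OC)cccc3[C@@H]2C(=O)OC)ccc1OCc1ccccc1.COc1cc([C@H]2Oc3c(OC)cccc3[C@H]2C(=O)OC)ccc1OCc1ccccc1
F5 | step 4 | racemic trans ester, methyl (2R,3R)- and (2S,3S)-2-[4-(benzyloxy)-3-methoxyphenyl]-7-methoxy-2,3-dihydro-1-benzofuran-3-carboxylate (1:1) | COc1cc([C@@H]2Oc3c(OC)cccc3[C@H]2C(=O)OC)ccc1OCc1ccccc1.COc1cc([C@H]2Oc3c(OC)cccc3[C@@H]2C(=O)OC)ccc1OCc1ccccc1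
F6 | step 4 | racemic trans alcohol, [(2R,3S)- and (2S,3R)-2-[4-(benzyloxy)-3-methoxyphenyl]-7-methoxy-2,3-dihydro-1-benzofuran-3-yl]methanol (1:1) | COc1cc([C@@H]2Oc3c(OC)cccc3[C@H]2CO)ccc1OCc1ccccc1.COc1cc([C@H]2Oc3c(OC)cccc3[C@@H]2CO)ccc1OCc1ccccc1
F7 | step 4 | [(2S,3R)-2-[4-(benzyloxy)-3-methoxyphenyl]-7-methoxy-2,3-dihydro-1-benzofuran-3-yl]methanol | COc1cc([C@H]2Oc3c(OC)cccc3[C@@H]2CO)ccc1OCc1ccccc1
F8 | step 2 | methyl 2-[2-{[4-(benzyloxy)-3-methoxyphenyl]methoxy}-3-methoxyphenyl]-2-oxoacetate | COC(=O)C(=O)c1cccc(OC)c1OCc1ccc(OCc2ccccc2)c(OC)c1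
F9 | step 2 | methyl 2-[2-{[4-(benzyloxy)-3-methoxyphenyl]methoxy}-3-methoxyphenyl]-2-[2-(4-methylbenzenesulfonyl)hydrazinylidene]acetate | COC(=O)C(=NNS(=O)(=O)c1ccc(C)cc1)c1cccc(OC)c1OCc1ccc(OCc2ccccc2)c(OC)c1
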